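**Plan**
Cuts, in retrosynthetic order: the three pivalate C–O bonds on the dihydrobenzofuran (DHB) half; indane C3–C3a; ring A–C1 and the H/B pair across an alkyne; alkyne–C5 of the DHB; DHB C2–C3; C2–C3 of the future indane.
Feature that allows the key step: indane C3 carries a free 4-hydroxyphenyl ring and is bonded to C3a of ring A, a carbon ortho to the C4 hydroxyl and para to the C6 hydroxyl. C3–C3a therefore joins the exocyclic carbon of a para-quinone methide to a resorcinol carbon held five atoms away.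
Forward order: the DHB ring is closed first (rhodium carbene C–H insertion), the chain is joined alkyne → (Z)-alkenylboronate → (E)-triaryl alkene, and the five-membered indane ring is closed last by a flavoprotein oxidase.
Stereochemistry: C2 comes from an Evans benzylation, DHB C3 from the chiral dirhodium catalyst, DHB C2 from equilibration to trans, the alkene geometry from syn borylcupration plus retentive Suzuki coupling, and C3 from C2 during ring closure.
Protecting groups: TIPS ethers sit on every phenol that must be free for the oxidase and pivalates on the three DHB phenols. The pivalate on the 2-aryl group hides the only other 4-hydroxybenzylic C–H and comes off by methanolysis, not by a Lewis acid that would open the DHB ring.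

Key step: step 23

Abbreviations and numbering: TIPS = triisopropylsilyl; Piv = pivaloyl; Bpin = pinacolboronate; indane atoms C1–C7a with ring A as the fused benzene ring; C1, C2 and C3 keep these labels in all open-chain precursors.
Assumption: Rh2(R-PTAD)4 is taken to give the (3R) centre of the dihydrobenzofuran; if the first run shows the opposite sense, the commercial S antipode is used and nothing else changes.

Step 1
Reactants: 1 4-hydroxybenzaldehyde
Product: 2 4-(TIPS-oxy)benzaldehyde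
Conditions: TIPSCl, imidazole, DMF, rt
Reagents that add atoms: triisopropylsilyl chloride, CC(C)[Si](Cl)(C(C)C)C(C)C
Why: Routine imidazole-promoted silylation of a phenol; the bulky TIPS ether is chosen because it must outlast enolates, organolithiums, hot hydrazine and aqueous phosphate later on.

Step 2
Reactants: 2 4-(TIPS-oxy)benzaldehyde
Product: 3 4-(TIPS-oxy)benzyl alcohol
Conditions: NaBH4, MeOH, 0 °C
Reagents that add atoms: none
Why: Borohydride reduction of an aromatic aldehyde, which leaves the aryl silyl ether untouched.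

Step 3
Reactants: 3 4-(TIPS-oxy)benzyl alcohol
Product: 4 4-(TIPS-oxy)benzyl bromide
Conditions: CBr4, PPh3, CH2Cl2, 0 °C
Reagents that add atoms: carbon tetrabromide, BrC(Br)(Br)Br
Why: The Appel bromination is neutral, so the easily ionised 4-silyloxybenzylic bromide never meets acid and can be used at once.

Step 4
Reactants: 5 5-bromoresorcinol
Product: 6 1-bromo-3,5-bis(TIPS-oxy)benzene
Conditions: TIPSCl, imidazole, DMF, rt
Reagents that add atoms: triisopropylsilyl chloride, CC(C)[Si](Cl)(C(C)C)C(C)C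
Why: Same phenol silylation as in step 1; the product serves twice, as Grignard precursor in step 13 and as donor of ring A in step 21.

Step 5
Reactants: 7 3,5-dihydroxyphenylacetic acid
Product: 9 [3,5-bis(TIPS-oxy)phenyl]acetic acid, via silyl ester 8 (not isolated)
Conditions: TIPSCl, imidazole, DMF, rt; then K2CO3, THF/MeOH/H2O, rt; then 1 M HCl to pH 3
Reagents that add atoms: triisopropylsilyl chloride, CC(C)[Si](Cl)(C(C)C)C(C)C
Why: Exhaustive silylation followed by selective hydrolysis of the far more labile silyl ester is the usual way to an O-silylated phenolic acid.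

Step 6
Reactants: 9 [3,5-bis(TIPS-oxy)phenyl]acetic acid; 10 (S)-4-benzyl-2-oxazolidinone
Product: 12 (4S)-4-benzyl-3-{[3,5-bis(TIPS-oxy)phenyl]acetyl}oxazolidin-2-one, via mixed pivalic anhydride 11 (not isolated)
Conditions: PivCl, Et3N, THF, −20 °C; then LiCl, 10, −20 °C → rt
Reagents that add atoms: none
Why: Mixed-anhydride N-acylation of an Evans oxazolidinone under LiCl/Et3N conditions needs no strong base and suits arylacetic acids.

Step 7
Reactants: 12 (4S)-4-benzyl-3-{[3,5-bis(TIPS-oxy)phenyl]acetyl}oxazolidin-2-one; 4 4-(TIPS-oxy)benzyl bromide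
Product: 14 (4S)-4-benzyl-3-{(2S)-2-[3,5-bis(TIPS-oxy)phenyl]-3-[4-(TIPS-oxy)phenyl]propanoyl}oxazolidin-2-one, via sodium enolate 13 (not isolated)
Conditions: NaN(SiMe3)2, THF, −78 °C; then 4, −78 → −30 °C
Reagents that add atoms: none
Why: Evans alkylation: the chelated (Z)-enolate is shielded on one face by the C4 benzyl group, so the benzylic bromide enters from the other face and sets C2 of the future indane as (S).

Step 8
Reactants: 14 alkylated imide
Product: 15 (2S)-2-[3,5-bis(TIPS-oxy)phenyl]-3-[4-(TIPS-oxy)phenyl]propan-1-ol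
Conditions: LiBH4, MeOH (1 equiv), Et2O, 0 °C
Reagents that add atoms: none
Why: Reductive cleavage of the imide with LiBH4 gives the primary alcohol without disturbing the base-sensitive C2 centre and returns the auxiliary.

Step 9
Reactants: 15 (2S)-alcohol
Product: 16 (2S)-2-[3,5-bis(TIPS-oxy)phenyl]-3-[4-(TIPS-oxy)phenyl]propanal
Conditions: Dess–Martin periodinane, CH2Cl2, 0 °C
Reagents that add atoms: none
Why: The Dess–Martin oxidation is fast and nearly neutral, which protects the configurationally labile alpha-aryl aldehyde; the product is carried on without chromatography.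

Step 10
Reactants: 16 (2S)-aldehyde
Product: 17 (3R)-1,1-dibromo-3-[3,5-bis(TIPS-oxy)phenyl]-4-[4-(TIPS-oxy)phenyl]but-1-ene
Conditions: CBr4, PPh3, CH2Cl2, 0 °C
Reagents that add atoms: carbon tetrabromide, BrC(Br)(Br)Br
Why: First half of the Corey–Fuchs sequence (Ramirez olefination), a non-basic Wittig-type reaction that removes the acidifying carbonyl group at once; the descriptor changes by priority only.

Step 11
Reactants: 17 (3R)-dibromoalkene
Product: 19 (3R)-3-[3,5-bis(TIPS-oxy)phenyl]-4-[4-(TIPS-oxy)phenyl]but-1-yne, via lithium acetylide 18 (not isolated)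
Conditions: n-BuLi (2 equiv), THF, −78 °C; then H2O
Reagents that add atoms: none
Why: Second half of the Corey–Fuchs sequence (bromine–lithium exchange, then Fritsch–Buttenberg–Wiechell rearrangement), run cold and with no excess base so that the propargylic C2–H stays in place.

Step 12
Reactants: 20 5-iodosalicylaldehyde; 3 4-(TIPS-oxy)benzyl alcohol
Product: 21 5-iodo-2-[4-(TIPS-oxy)benzyloxy]benzaldehyde
Conditions: PPh3, DIAD, THF, 0 °C → rt
Reagents that add atoms: none
Why: Mitsunobu etherification of the acidic salicylaldehyde phenol with a primary benzylic alcohol is neutral enough for the aryl silyl ether.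

Step 13
Reactants: 6 1-bromo-3,5-bis(TIPS-oxy)benzene; 21 5-iodo-2-[4-(TIPS-oxy)benzyloxy]benzaldehyde
Product: 23 racemic [3,5-bis(TIPS-oxy)phenyl]{5-iodo-2-[4-(TIPS-oxy)benzyloxy]phenyl}methanol, via aryl Grignard reagent 22 (not isolated)
Conditions: 6, Mg, THF, 40 °C; then 21, THF, −20 °C; then H2O
Reagents that add atoms: none
Why: Grignard addition to an aldehyde; unlike an aryllithium, the magnesium reagent does not exchange with the aryl iodide at this temperature, and the new carbinol centre is erased in step 14.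

Step 14
Reactants: 23 racemic diaryl carbinol
Product: 24 [3,5-bis(TIPS-oxy)phenyl]{5-iodo-2-[4-(TIPS-oxy)benzyloxy]phenyl}methanone
Conditions: MnO2, CH2Cl2, rt
Reagents that add atoms: none
Why: MnO2 oxidation of a doubly benzylic alcohol is selective and neutral.

Step 15
Reactants: 24 diaryl ketone
Product: 25 hydrazone of 24 (E/Z mixture)
Conditions: N2H4·H2O (excess), AcOH (cat.), EtOH, 80 °C
Reagents that add atoms: hydrazine hydrate, NN.O
Why: Acid-catalysed condensation of a diaryl ketone with hydrazine, the excess suppressing azine formation and the acetic acid buffering the medium for the TIPS ethers.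

Step 16
Reactants: 25 hydrazone
Product: 27 (2S,3R)-cis-3-[3,5-bis(TIPS-oxy)phenyl]-5-iodo-2-[4-(TIPS-oxy)phenyl]-2,3-dihydrobenzofuran, via diaryldiazomethane 26 (not isolated)
Conditions: MnO2, CH2Cl2, rt, filtration; then Rh2(R-PTAD)4 (1 mol %), CH2Cl2, 0 °C
Reagents that add atoms: none
Why: MnO2 dehydrogenates the hydrazone to the donor/donor diazo compound, whose dirhodium carbene undergoes enantioselective 1,5-C–H insertion into the benzylic ether methylene; the chiral carboxylate ligands fix C3 as (R) and the concerted insertion places the two aryl groups cis.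

Step 17
Reactants: 27 cis-dihydrobenzofuran tris(TIPS ether)
Product: 30 5-[(2R,3R)-2-(4-hydroxyphenyl)-5-iodo-2,3-dihydrobenzofuran-3-yl]benzene-1,3-diol, via cis triol 28 (not isolated), via ring-opened quinone methide 29 (not isolated)
Conditions: TBAF, THF, 0 °C → rt; then AcOH
Reagents that add atoms: none
Why: After fluoride desilylation the phenoxide para to C2 expels the ring aryloxide and re-adds it (retro-oxa-Michael/oxa-Michael, as known for phenolic phenylcoumarans), so only C2 inverts, C3 is untouched and the more stable trans (2R,3R) isomer accumulates.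

Step 18
Reactants: 30 trans triol
Product: 31 (2R,3R)-trans-5-iodo-2-[4-(pivaloyloxy)phenyl]-3-[3,5-bis(pivaloyloxy)phenyl]-2,3-dihydrobenzofuran
Conditions: PivCl, Et3N, DMAP (cat.), CH2Cl2, 0 °C → rt
Reagents that add atoms: pivaloyl chloride, CC(C)(C)C(=O)Cl
Why: Exhaustive acylation gives esters that are orthogonal to fluoride and robust in steps 19 to 23; the ester on the 2-aryl group also shuts the ring-opening path of step 17 and hides that 4-hydroxybenzylic C–H from the oxidase.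

Step 19
Reactants: 19 (3R)-terminal alkyne; 31 iodo-dihydrobenzofuran tripivalate
Product: 32 internal alkyne: 31 with iodine replaced by the (3S)-3-[3,5-bis(TIPS-oxy)phenyl]-4-[4-(TIPS-oxy)phenyl]but-1-yn-1-yl group
Conditions: PdCl2(PPh3)2 (cat.), CuI (cat.), Et3N, THF, rt
Reagents that add atoms: none
Why: Sonogashira coupling of an aryl iodide runs at room temperature with a tertiary amine that harms neither pivalates nor the propargylic centre; because 31 is a single enantiomer, any C2 epimer carried from steps 9 to 11 becomes a separable diastereomer here.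

Step 20
Reactants: 32 internal alkyne
Product: 33 (Z)-alkenylboronate: Bpin on C1 and H on the carbon next to the dihydrobenzofuran ring with C2 unchanged in space (descriptor R)
Conditions: CuCl (cat.), P(p-tol)3, NaOtBu (cat.), B2pin2, MeOH, THF, rt
Reagents that add atoms: bis(pinacolato)diboron, CC1(C)OB(OC1(C)C)B1OC(C)(C)C(C)(C)O1
Why: Copper-catalysed formal hydroboration of an aryl alkyl alkyne (syn borylcupration, then protonation by MeOH) puts copper next to the aryl ring and boron on C1, so H and B end up cis and the geometry of the later alkene is fixed.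

Step 21
Reactants: 33 (Z)-alkenylboronate; 6 1-bromo-3,5-bis(TIPS-oxy)benzene
Product: 34 protected seco compound: (E)-alkene with ring A as its bis(TIPS ether) on C1 trans to the dihydrobenzofuran ring and C2 (S)
Conditions: Pd(OAc)2 (cat.), SPhos, K3PO4, toluene/H2O, 60 °C
Reagents that add atoms: none
Why: The Suzuki–Miyaura coupling proceeds with retention at the alkenyl carbon, so ring A takes the place of boron, cis to the vinylic hydrogen.

Step 22
Reactants: 34 protected seco compound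
Product: 35 seco compound: pentaphenol tripivalate with a C3 methylene and C2 (S) and an (E)-alkene and a (2R,3R)-dihydrobenzofuran
Conditions: TBAF, AcOH, THF, 0 °C → rt, under argon
Reagents that add atoms: none
Why: Fluoride buffered with acetic acid cleaves the five aryl silyl ethers in a medium that is never basic, so the pivalates, the alkene and the allylic C2–H survive.

Step 23
Reactants: 35 seco compound
Product: 37 indane tripivalate: (2S,3S)-trans-indane with an (E)-exocyclic alkene and a (2R,3R)-dihydrobenzofuran, via para-quinone methide 36 (not isolated)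
Conditions: evolved eugenol oxidase variant (FAD-dependent, vanillyl alcohol oxidase family), air, catalase, K2HPO4/KH2PO4 buffer pH 7.5, DMSO as cosolvent, 25 °C
Reagents that add atoms: none
Why: Proposed new method: the oxidase binds the single 4-alkylphenol of 35 as its phenolate and moves a hydride from the C3 methylene to the flavin, which O2 reoxidises with release of H2O2, so para-quinone methide 36 arises by a two-electron path and no phenoxyl radical is involved. The closest known reaction type is the oxidation of 4-alkyl-, 4-allyl- and 4-(alkoxymethyl)phenols through enzyme-bound para-quinone methides by vanillyl alcohol oxidase and eugenol oxidase, where water normally adds; new here are the size of the substrate, which calls for a variant with an opened substrate channel, and the capture of the methide by an internal carbon nucleophile. Ring A, a free resorcinol that is partly ionised at this pH, attacks the exocyclic methide carbon with the carbon next to its link to C1 (ortho to one hydroxyl, para to the other) in a 5-exo-trig vinylogous Friedel–Crafts addition that forms C3–C3a and the five-membered ring, and two tautomerisations restore both arenes. The new C3 stereocentre is set by C2: in the envelope-like transition state the cyclohexadienone end of the methide lies on the face away from the C2 aryl group, which gives the trans (2S,3S) indane, also the more stable isomer. Site selectivity follows from the mechanism, since hydride loss needs a C–H para to a free phenol: the four resorcinol hydroxyls are meta to their benzylic carbons and the 2-aryl group of the dihydrobenzofuran is blocked as its pivalate. The closure must also outrun hydration of 36 and its tautomerisation by loss of the C2 hydrogen, which the five-atom tether, the unetherified ring A and a variant without the water-activating carboxylate are meant to secure.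

Step 24
Reactants: 37 indane tripivalate
Product: 38 target CNP0184753.1
Conditions: K2CO3, degassed MeOH, under argon, 0 °C → rt; then 1 M HCl to pH 5
Reagents that add atoms: none
Why: Base-mediated methanolysis of aryl esters is the standard mild release of stilbenoid polyphenols and, unlike a Lewis-acid ether cleavage, neither opens the dihydrobenzofuran nor shifts the exocyclic alkene into the ring.

**Compound list**
1 | 4-hydroxybenzaldehyde | O=Cc1ccc(O)cc1 | starting material
2 | 4-(TIPS-oxy)benzaldehyde | O=Cc1ccc(O[Si](C(C)C)(C(C)C)C(C)C)cc1 | intermediate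
3 | 4-(TIPS-oxy)benzyl alcohol | OCc1ccc(O[Si](C(C)C)(C(C)C)C(C)C)cc1 | intermediate
4 | 4-(TIPS-oxy)benzyl bromide | BrCc1ccc(O[Si](C(C)C)(C(C)C)C(C)C)cc1 | intermediate
5 | 5-bromoresorcinol | Oc1cc(O)cc(Br)c1 | starting material
6 | 1-bromo-3,5-bis(TIPS-oxy)benzene | Brc1cc(O[Si](C(C)C)(C(C)C)C(C)C)cc(O[Si](C(C)C)(C(C)C)C(C)C)c1 | intermediate
7 | 3,5-dihydroxyphenylacetic acid | OC(=O)Cc1cc(O)cc(O)c1 | starting material
8 | triisopropylsilyl [3,5-bis(TIPS-oxy)phenyl]acetate (not isolated) | CC(C)[Si](C(C)C)(C(C)C)OC(=O)Cc1cc(O[Si](C(C)C)(C(C)C)C(C)C)cc(O[Si](C(C)C)(C(C)C)C(C)C)c1 | intermediate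
9 | [3,5-bis(TIPS-oxy)phenyl]acetic acid | OC(=O)Cc1cc(O[Si](C(C)C)(C(C)C)C(C)C)cc(O[Si](C(C)C)(C(C)C)C(C)C)c1 | intermediate
10 | (S)-4-benzyl-2-oxazolidinone | O=C1N[C@@H](Cc2ccccc2)CO1 | starting material
11 | [3,5-bis(TIPS-oxy)phenyl]acetic pivalic anhydride (not isolated) | CC(C)(C)C(=O)OC(=O)Cc1cc(O[Si](C(C)C)(C(C)C)C(C)C)cc(O[Si](C(C)C)(C(C)C)C(C)C)c1 | intermediate
12 | (4S)-4-benzyl-3-{[3,5-bis(TIPS-oxy)phenyl]acetyl}oxazolidin-2-one | O=C(Cc1cc(O[Si](C(C)C)(C(C)C)C(C)C)cc(O[Si](C(C)C)(C(C)C)C(C)C)c1)N1[C@@H](Cc2ccccc2)COC1=O | intermediate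
13 | sodium (Z)-enolate of 12 (not isolated) | [Na+].[O-]/C(=C\c1cc(O[Si](C(C)C)(C(C)C)C(C)C)cc(O[Si](C(C)C)(C(C)C)C(C)C)c1)N1[C@@H](Cc2ccccc2)COC1=O | intermediate
14 | (4S)-4-benzyl-3-{(2S)-2-[3,5-bis(TIPS-oxy)phenyl]-3-[4-(TIPS-oxy)phenyl]propanoyl}oxazolidin-2-one | CC(C)[Si](C(C)C)(C(C)C)Oc1ccc(C[C@@H](c2cc(O[Si](C(C)C)(C(C)C)C(C)C)cc(O[Si](C(C)C)(C(C)C)C(C)C)c2)C(=O)N2[C@@H](Cc3ccccc3)COC2=O)cc1 | intermediate
15 | (2S)-2-[3,5-bis(TIPS-oxy)phenyl]-3-[4-(TIPS-oxy)phenyl]propan-1-ol | CC(C)[Si](C(C)C)(C(C)C)Oc1ccc(C[C@@H](c2cc(O[Si](C(C)C)(C(C)C)C(C)C)cc(O[Si](C(C)C)(C(C)C)C(C)C)c2)CO)cc1 | intermediate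
16 | (2S)-2-[3,5-bis(TIPS-oxy)phenyl]-3-[4-(TIPS-oxy)phenyl]propanal | CC(C)[Si](C(C)C)(C(C)C)Oc1ccc(C[C@@H](c2cc(O[Si](C(C)C)(C(C)C)C(C)C)cc(O[Si](C(C)C)(C(C)C)C(C)C)c2)C=O)cc1 | intermediate
17 | (3R)-1,1-dibromo-3-[3,5-bis(TIPS-oxy)phenyl]-4-[4-(TIPS-oxy)phenyl]but-1-ene | CC(C)[Si](C(C)C)(C(C)C)Oc1ccc(C[C@@H](c2cc(O[Si](C(C)C)(C(C)C)C(C)C)cc(O[Si](C(C)C)(C(C)C)C(C)C)c2)C=C(Br)Br)cc1 | intermediate
18 | lithium acetylide of 19 (not isolated) | CC(C)[Si](C(C)C)(C(C)C)Oc1ccc(C[C@@H](c2cc(O[Si](C(C)C)(C(C)C)C(C)C)cc(O[Si](C(C)C)(C(C)C)C(C)C)c2)C#C[Li])cc1 | intermediate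
19 | (3R)-3-[3,5-bis(TIPS-oxy)phenyl]-4-[4-(TIPS-oxy)phenyl]but-1-yne | CC(C)[Si](C(C)C)(C(C)C)Oc1ccc(C[C@@H](c2cc(O[Si](C(C)C)(C(C)C)C(C)C)cc(O[Si](C(C)C)(C(C)C)C(C)C)c2)C#C)cc1 | intermediate
20 | 5-iodosalicylaldehyde | O=Cc1cc(I)ccc1O | starting material
21 | 5-iodo-2-[4-(TIPS-oxy)benzyloxy]benzaldehyde | O=Cc1cc(I)ccc1OCc1ccc(O[Si](C(C)C)(C(C)C)C(C)C)cc1 | intermediate
22 | 3,5-bis(TIPS-oxy)phenylmagnesium bromide (not isolated) | Br[Mg]c1cc(O[Si](C(C)C)(C(C)C)C(C)C)cc(O[Si](C(C)C)(C(C)C)C(C)C)c1 | intermediate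
23 | racemic [3,5-bis(TIPS-oxy)phenyl]{5-iodo-2-[4-(TIPS-oxy)benzyloxy]phenyl}methanol | OC(c1cc(O[Si](C(C)C)(C(C)C)C(C)C)cc(O[Si](C(C)C)(C(C)C)C(C)C)c1)c1cc(I)ccc1OCc1ccc(O[Si](C(C)C)(C(C)C)C(C)C)cc1 | intermediate
24 | [3,5-bis(TIPS-oxy)phenyl]{5-iodo-2-[4-(TIPS-oxy)benzyloxy]phenyl}methanone | O=C(c1cc(O[Si](C(C)C)(C(C)C)C(C)C)cc(O[Si](C(C)C)(C(C)C)C(C)C)c1)c1cc(I)ccc1OCc1ccc(O[Si](C(C)C)(C(C)C)C(C)C)cc1 | intermediate
25 | hydrazone of 24 (E/Z mixture) | NN=C(c1cc(O[Si](C(C)C)(C(C)C)C(C)C)cc(O[Si](C(C)C)(C(C)C)C(C)C)c1)c1cc(I)ccc1OCc1ccc(O[Si](C(C)C)(C(C)C)C(C)C)cc1 | intermediate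
26 | diaryldiazomethane from 25 (not isolated) | [N-]=[N+]=C(c1cc(O[Si](C(C)C)(C(C)C)C(C)C)cc(O[Si](C(C)C)(C(C)C)C(C)C)c1)c1cc(I)ccc1OCc1ccc(O[Si](C(C)C)(C(C)C)C(C)C)cc1 | intermediate
27 | (2S,3R)-cis-3-[3,5-bis(TIPS-oxy)phenyl]-5-iodo-2-[4-(TIPS-oxy)phenyl]-2,3-dihydrobenzofuran | Ic1ccc2c(c1)[C@@H](c1cc(O[Si](C(C)C)(C(C)C)C(C)C)cc(O[Si](C(C)C)(C(C)C)C(C)C)c1)[C@@H](c1ccc(O[Si](C(C)C)(C(C)C)C(C)C)cc1)O2 | intermediate
28 | (2S,3R)-cis triol (not isolated) | Ic1ccc2c(c1)[C@@H](c1cc(O)cc(O)c1)[C@@H](c1ccc(O)cc1)O2 | intermediate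
29 | ring-opened para-quinone methide, (R) at the diarylmethine carbon (not isolated) | Oc1ccc(I)cc1[C@@H](c1cc(O)cc(O)c1)C=C1C=CC(=O)C=C1 | intermediate
30 | 5-[(2R,3R)-2-(4-hydroxyphenyl)-5-iodo-2,3-dihydrobenzofuran-3-yl]benzene-1,3-diol | Ic1ccc2c(c1)[C@@H](c1cc(O)cc(O)c1)[C@H](c1ccc(O)cc1)O2 | intermediate
31 | (2R,3R)-trans-5-iodo-2-[4-(pivaloyloxy)phenyl]-3-[3,5-bis(pivaloyloxy)phenyl]-2,3-dihydrobenzofuran | Ic1ccc2c(c1)[C@@H](c1cc(OC(=O)C(C)(C)C)cc(OC(=O)C(C)(C)C)c1)[C@H](c1ccc(OC(=O)C(C)(C)C)cc1)O2 | intermediate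
32 | internal alkyne, C2 (S), dihydrobenzofuran (2R,3R) | CC(C)[Si](C(C)C)(C(C)C)Oc1ccc(C[C@@H](c2cc(O[Si](C(C)C)(C(C)C)C(C)C)cc(O[Si](C(C)C)(C(C)C)C(C)C)c2)C#Cc2ccc3c(c2)[C@@H](c2cc(OC(=O)C(C)(C)C)cc(OC(=O)C(C)(C)C)c2)[C@H](c2ccc(OC(=O)C(C)(C)C)cc2)O3)cc1 | intermediate
33 | (Z)-alkenylboronate with Bpin on C1, C2 descriptor (R) | CC(C)[Si](C(C)C)(C(C)C)Oc1ccc(C[C@@H](c2cc(O[Si](C(C)C)(C(C)C)C(C)C)cc(O[Si](C(C)C)(C(C)C)C(C)C)c2)/C(B2OC(C)(C)C(C)(C)O2)=C\c2ccc3c(c2)[C@@H](c2cc(OC(=O)C(C)(C)C)cc(OC(=O)C(C)(C)C)c2)[C@H](c2ccc(OC(=O)C(C)(C)C)cc2)O3)cc1 | intermediate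
34 | protected seco compound, (E)-alkene, C2 (S) | CC(C)[Si](C(C)C)(C(C)C)Oc1ccc(C[C@@H](c2cc(O[Si](C(C)C)(C(C)C)C(C)C)cc(O[Si](C(C)C)(C(C)C)C(C)C)c2)/C(c2cc(O[Si](C(C)C)(C(C)C)C(C)C)cc(O[Si](C(C)C)(C(C)C)C(C)C)c2)=C\c2ccc3c(c2)[C@@H](c2cc(OC(=O)C(C)(C)C)cc(OC(=O)C(C)(C)C)c2)[C@H](c2ccc(OC(=O)C(C)(C)C)cc2)O3)cc1 | intermediate
35 | seco compound (pentaphenol tripivalate), (E)-alkene, C2 (S) | Oc1ccc(C[C@@H](c2cc(O)cc(O)c2)/C(c2cc(O)cc(O)c2)=C\c2ccc3c(c2)[C@@H](c2cc(OC(=O)C(C)(C)C)cc(OC(=O)C(C)(C)C)c2)[C@H](c2ccc(OC(=O)C(C)(C)C)cc2)O3)cc1 | intermediate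
36 | para-quinone methide of 35, C2 (S) (not isolated) | O=C1C=CC(=C[C@@H](c2cc(O)cc(O)c2)/C(c2cc(O)cc(O)c2)=C\c2ccc3c(c2)[C@@H](c2cc(OC(=O)C(C)(C)C)cc(OC(=O)C(C)(C)C)c2)[C@H](c2ccc(OC(=O)C(C)(C)C)cc2)O3)C=C1 | intermediate
37 | indane tripivalate, (2S,3S)-trans, (E)-alkene, dihydrobenzofuran (2R,3R) | Oc1ccc([C@H]2c3c(O)cc(O)cc3/C(=C/c3ccc4c(c3)[C@@H](c3cc(OC(=O)C(C)(C)C)cc(OC(=O)C(C)(C)C)c3)[C@H](c3ccc(OC(=O)C(C)(C)C)cc3)O4)[C@@H]2c2cc(O)cc(O)c2)cc1 | intermediate
38 | CNP0184753.1 | Oc1ccc([C@H]2c3c(O)cc(O)cc3/C(=C/c3ccc4c(c3)[C@@H](c3cc(O)cc(O)c3)[C@H](c3ccc(O)cc3)O4)[C@@H]2c2cc(O)cc(O)c2)cc1 | target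

**Step count**
Total steps: 24. Longest linear sequence: 15 steps (1 → 2 → 3 → 21 → 23 → 24 → 25 → 27 → 30 → 31 → 32 → 33 → 34 → 35 → 37 → 38).

**Steps most likely to fail**

Step 23 (new method).
- **What may go wrong:** there may be no turnover because the large substrate does not reach the flavin. Hydration or tautomerisation of the methide may outrun ring closure. The product may be oxidised further at its own tertiary C3–H.
- **Fallback:** it uses known chemistry. C3 is brought in at the benzylic ether oxidation level, so that acid instead of an oxidase releases the same methide. It sets out from 2 and 12 and comes back at 36.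
- **Route:** Aldehyde 2 is turned with HC(OMe)3 and catalytic TsOH in MeOH into 4-(TIPS-oxy)benzaldehyde dimethyl acetal F1.
- The enolate made from 12 with TiCl4 and iPr2NEt in CH2Cl2 is alkylated by the oxocarbenium ion from F1 on the same face that step 7 uses. This gives the C3-methoxy imide F2. Its C3 epimers need no separation because C3 becomes planar later.
- The operations of steps 8 to 11 then lead through the C3-methoxy alcohol F3, the C3-methoxy aldehyde F4 (kept cold and used at once) and the C3-methoxy dibromoalkene F5 to the C3-methoxy alkyne F6.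
- The operations of steps 19 to 22, with 31 and 6, lead through the C3-methoxy internal alkyne F7, the C3-methoxy alkenylboronate F8 and the protected C3-methoxy triaryl alkene F9 to the C3-methoxy pentaphenol F10.
- A catalytic amount of diphenyl phosphate in MeCN at rt ionises the 4-hydroxybenzylic ether of F10 to 36, which closes to 37 as in step 23.
- **Precedent:** acid-catalysed generation of para-quinone methides from 4-hydroxybenzylic alcohols and ethers, and their capture by electron-rich arenes, are established reactions.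

Step 20.
- **What may go wrong:** borylcupration may show poor regioselectivity at the alkyne carbon next to the branched C2. A slow reaction would give the alkoxide time to attack the pivalates or to shift the propargylic hydrogen.

Step 15.
- **What may go wrong:** aryl silyl ethers may be lost in hot hydrazine, and condensation at the hindered ketone may be incomplete.
- **Fallback:** the diazo compound is reached by elimination instead of oxidation. It sets out from 24 and comes back at 26.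
- **Route:** Ketone 24 is condensed with TsNHNH2 and catalytic pyridinium tosylate in dioxane at 70 °C to give the N-tosylhydrazone F11.
- Its sodium salt (NaH, THF) is warmed in a Bamford–Stevens reaction to release 26, which is filtered and passed to the rhodium catalyst as in step 16.

Further compounds
F1 | step 23 | 4-(TIPS-oxy)benzaldehyde dimethyl acetal | COC(OC)c1ccc(O[Si](C(C)C)(C(C)C)C(C)C)cc1
F2 | step 23 | C3-methoxy imide, C2 placed as in 14, C3 epimers | CC(C)[Si](C(C)C)(C(C)C)Oc1ccc(C(OC)[C@@H](c2cc(O[Si](C(C)C)(C(C)C)C(C)C)cc(O[Si](C(C)C)(C(C)C)C(C)C)c2)C(=O)N2[C@@H](Cc3ccccc3)COC2=O)cc1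
F3 | step 23 | C3-methoxy alcohol | CC(C)[Si](C(C)C)(C(C)C)Oc1ccc(C(OC)[C@@H](c2cc(O[Si](C(C)C)(C(C)C)C(C)C)cc(O[Si](C(C)C)(C(C)C)C(C)C)c2)CO)cc1
F4 | step 23 | C3-methoxy aldehyde | CC(C)[Si](C(C)C)(C(C)C)Oc1ccc(C(OC)[C@@H](c2cc(O[Si](C(C)C)(C(C)C)C(C)C)cc(O[Si](C(C)C)(C(C)C)C(C)C)c2)C=O)cc1
F5 | step 23 | C3-methoxy dibromoalkene | CC(C)[Si](C(C)C)(C(C)C)Oc1ccc(C(OC)[C@@H](c2cc(O[Si](C(C)C)(C(C)C)C(C)C)cc(O[Si](C(C)C)(C(C)C)C(C)C)c2)C=C(Br)Br)cc1
F6 | step 23 | C3-methoxy alkyne | CC(C)[Si](C(C)C)(C(C)C)Oc1ccc(C(OC)[C@@H](c2cc(O[Si](C(C)C)(C(C)C)C(C)C)cc(O[Si](C(C)C)(C(C)C)C(C)C)c2)C#C)cc1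
F7 | step 23 | C3-methoxy internal alkyne | CC(C)[Si](C(C)C)(C(C)C)Oc1ccc(C(OC)[C@@H](c2cc(O[Si](C(C)C)(C(C)C)C(C)C)cc(O[Si](C(C)C)(C(C)C)C(C)C)c2)C#Cc2ccc3c(c2)[C@@H](c2cc(OC(=O)C(C)(C)C)cc(OC(=O)C(C)(C)C)c2)[C@H](c2ccc(OC(=O)C(C)(C)C)cc2)O3)cc1
F8 | step 23 | C3-methoxy alkenylboronate | CC(C)[Si](C(C)C)(C(C)C)Oc1ccc(C(OC)[C@@H](c2cc(O[Si](C(C)C)(C(C)C)C(C)C)cc(O[Si](C(C)C)(C(C)C)C(C)C)c2)/C(B2OC(C)(C)C(C)(C)O2)=C\c2ccc3c(c2)[C@@H](c2cc(OC(=O)C(C)(C)C)cc(OC(=O)C(C)(C)C)c2)[C@H](c2ccc(OC(=O)C(C)(C)C)cc2)O3)cc1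
F9 | step 23 | protected C3-methoxy triaryl alkene | CC(C)[Si](C(C)C)(C(C)C)Oc1ccc(C(OC)[C@@H](c2cc(O[Si](C(C)C)(C(C)C)C(C)C)cc(O[Si](C(C)C)(C(C)C)C(C)C)c2)/C(c2cc(O[Si](C(C)C)(C(C)C)C(C)C)cc(O[Si](C(C)C)(C(C)C)C(C)C)c2)=C\c2ccc3c(c2)[C@@H](c2cc(OC(=O)C(C)(C)C)cc(OC(=O)C(C)(C)C)c2)[C@H](c2ccc(OC(=O)C(C)(C)C)cc2)O3)cc1
F10 | step 23 | C3-methoxy pentaphenol | Oc1ccc(C(OC)[C@@H](c2cc(O)cc(O)c2)/C(c2cc(O)cc(O)c2)=C\c2ccc3c(c2)[C@@H](c2cc(OC(=O)C(C)(C)C)cc(OC(=O)C(C)(C)C)c2)[C@H](c2ccc(OC(=O)C(C)(C)C)cc2)O3)cc1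
F11 | step 15 | N-tosylhydrazone of 24 | Cc1ccc(cc1)S(=O)(=O)NN=C(c1cc(O[Si](C(C)C)(C(C)C)C(C)C)cc(O[Si](C(C)C)(C(C)C)C(C)C)c1)c1cc(I)ccc1OCc1ccc(O[Si](C(C)C)(C(C)C)C(C)C)cc1
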